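**Plan**

1. Numbering used throughout: ring C1 (=CH2), C2, C3, C4 (H, Me), C5 (Me and the side chain C11H2–C12H(O-acyl)(3-furyl)), C6, C7=C8 (Z), C9=C10 (CO2Me), with C10 bonded to C1.
2. The retrosynthesis cuts the C12 ester, then the ring at C9=C10 (intramolecular Horner–Wadsworth–Emmons), then C12–furyl, C10–CO2Me, C1–C2 (Negishi), C7=C8 (Still–Gennari) and C11–C12 (alkyne homologation).
3. This leaves a C7 aldehyde and a C2 acid on a C3–C4–C5–C6 core; joining C2 to C7 as a silyl enol ether gives a cyclohexene (C5, C6, C7, C2, C3, C4), which a [4+2] cycloaddition cuts at C3–C4 and C5–C6 into (E)-2-methylbut-2-enal and a 2-silyloxybutadiene.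
4. The enabling feature: inside that six-membered ring the C4 and C5 methyl groups are cis and C5 carries C11 as a formyl group, which is what an E-configured α,β-dimethyl enal delivers; the C2=C7 enol ether marks the cleavage site and keeps C2 (acid) and C7 (aldehyde) distinct.
5. Forward order: cyclohexene (step 2), ozonolytic opening (step 4), chain growth at C7, C2 and C11 with the furan added only after the ozonolysis, ten-membered ring closed at C9=C10 (step 17), acylation last.
6. Stereochemistry: C4 and C5 from the catalyst-controlled cycloaddition (cis relation from the E alkene), C12 from a ligand-controlled furyl transfer, the acyl centre from (R)-2-methylbutanoic acid, C7=C8 from the Z-selective olefination, C9=C10 from the ring constraint.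

Key step: step 2

Remark: the oxazaborolidinium ion from (S)-α,α-diphenylprolinol is assumed to expose the enal face that leads to (1R,6R)-4; if the facial sense is the opposite one, the (R)-prolinol catalyst is used and nothing else changes.
Remark: (−)-MIB is assumed to deliver the furyl group to the Si face of aldehyde 17 (R at C12), as in its alkyl and aryl transfers; otherwise (+)-MIB is used.

**Route**

Step 1
Reactants: 1 methyl vinyl ketone
Product: 2 2-(triisopropylsilyloxy)buta-1,3-diene
Conditions: iPr3SiOTf, Et3N, Et2O, 0 → 25 °C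
Reagents that add atoms: triisopropylsilyl trifluoromethanesulfonate, CC(C)[Si](OS(=O)(=O)C(F)(F)F)(C(C)C)C(C)C
Why: Silyl enol ether formation by soft enolisation of the methyl ketone with a silyl triflate and an amine should give the cross-conjugated 2-silyloxydiene, whose bulky silyl group makes it robust enough to isolate.

Step 2
Reactants: 2 2-(triisopropylsilyloxy)buta-1,3-diene; 3 tiglic aldehyde [(E)-2-methylbut-2-enal]
Product: 4 (1R,6R)-1,6-dimethyl-4-(triisopropylsilyloxy)cyclohex-3-ene-1-carbaldehyde
Conditions: (S)-B-(o-tolyl)oxazaborolidine from (S)-α,α-diphenylprolinol (20 mol %) protonated with HNTf2 (18 mol %), 2 (2 equiv), CH2Cl2, −78 → −40 °C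
Reagents that add atoms: none
Why: The protonated oxazaborolidine binds the formyl oxygen of 3 and lowers its LUMO, so that a concerted, asynchronous normal-demand Diels–Alder reaction with the electron-rich diene 2 should proceed at low temperature; the closest known reaction type is the oxazaborolidinium-catalysed cycloaddition of α-substituted enals to 2-silyloxybutadienes. The cyclohexene C5–C6–C7–C2–C3–C4 closes by suprafacial [4+2] addition on both partners, the CH2 terminus next to the silyloxy carbon bonding to the β-carbon (C3–C4) and the other terminus to the α-carbon (C5–C6). The cis relation of the methyl groups on C4 and C5 is a direct transfer of the E geometry of 3. The absolute configuration at C4 and at the quaternary C5 is set by the catalyst, whose aryl group shields one face of the s-trans enal held by the B–O bond and a formyl C–H···O contact. The step needs "para" regiochemistry, which the donor oxygen on C2 of the diene secures by making its neighbouring CH2 the more nucleophilic end. No endo/exo question arises because both diene termini are unsubstituted.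

Step 3
Reactants: 4 (1R,6R)-1,6-dimethyl-4-(triisopropylsilyloxy)cyclohex-3-ene-1-carbaldehyde
Product: 5 (4R,5R)-4-ethynyl-4,5-dimethyl-1-(triisopropylsilyloxy)cyclohex-1-ene
Conditions: dimethyl (1-diazo-2-oxopropyl)phosphonate, K2CO3, MeOH, 0 → 25 °C
Reagents that add atoms: dimethyl (1-diazo-2-oxopropyl)phosphonate (Ohira–Bestmann reagent), COP(=O)(OC)C(=[N+]=[N-])C(C)=O
Why: The Ohira–Bestmann variant of the Seyferth–Gilbert homologation should turn the non-enolisable C11 aldehyde into the C11≡C12 alkyne under carbonate/methanol conditions that the hindered silyl enol ether tolerates, adding C12 in a form inert to ozone.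

Step 4
Reactants: 5 (4R,5R)-4-ethynyl-4,5-dimethyl-1-(triisopropylsilyloxy)cyclohex-1-ene
Product: 7 (3R,4R)-4-ethynyl-3,4-dimethyl-6-oxohexanoic acid, via aldehyde triisopropylsilyl ester 6 (not isolated)
Conditions: O3, CH2Cl2/MeOH, −78 °C (Sudan Red 7B end point); Me2S, −78 → 25 °C; then THF/H2O/AcOH, 25 °C
Reagents that add atoms: ozone, [O-][O+]=O
Why: Ozonolysis should be selective because ozone attacks the electron-rich C2=C7 silyl enol ether far faster than the alkyne; C2 emerges as a silyl ester (hydrolysed to the acid) and C7 as the aldehyde, so the two chain ends are already differentiated.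

Step 5
Reactants: 7 (3R,4R)-4-ethynyl-3,4-dimethyl-6-oxohexanoic acid
Product: 8 (3R,4R,6Z)-4-ethynyl-8-methoxy-3,4-dimethyl-8-oxooct-6-enoic acid
Conditions: methyl bis(2,2,2-trifluoroethyl)phosphonoacetate (2.2 equiv), KN(SiMe3)2 (2.2 equiv), 18-crown-6, THF, −78 °C; then 1 M HCl work-up
Reagents that add atoms: methyl bis(2,2,2-trifluoroethyl)phosphonoacetate, COC(=O)CP(=O)(OCC(F)(F)F)OCC(F)(F)F
Why: Still–Gennari olefination of the unhindered C7 aldehyde should give the Z C7=C8 enoate under kinetic control (fast elimination from the electron-poor phosphonate with a dissociated potassium counter-ion), the carboxylate being a spectator after it has consumed one equivalent of the phosphonate anion.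

Step 6
Reactants: 8 (3R,4R,6Z)-4-ethynyl-8-methoxy-3,4-dimethyl-8-oxooct-6-enoic acid
Product: 10 methyl (2Z,5R,6R)-5-ethynyl-8-hydroxy-5,6-dimethyloct-2-enoate, via mixed isobutyl carbonic anhydride 9 (not isolated)
Conditions: iBuOCOCl, N-methylmorpholine, THF, −15 °C; then NaBH4, H2O, 0 °C
Reagents that add atoms: none
Why: Borohydride reduction of a mixed carbonic anhydride reduces only the activated C2 carboxyl, so the conjugated methyl ester and the alkyne should remain untouched (chemoselective acid-to-alcohol reduction).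

Step 7
Reactants: 10 methyl (2Z,5R,6R)-5-ethynyl-8-hydroxy-5,6-dimethyloct-2-enoate
Product: 11 methyl (2Z,5R,6R)-5-ethynyl-8-iodo-5,6-dimethyloct-2-enoate
Conditions: I2, PPh3, imidazole, CH2Cl2, 0 → 25 °C
Reagents that add atoms: iodine, II
Why: Appel-type iodination of the unhindered primary C2 alcohol proceeds by SN2 displacement of the oxyphosphonium group and does not affect the enoate or the alkyne.

Step 8
Reactants: 12 2,3-dibromopropene; 13 triethyl phosphite
Product: 14 diethyl (2-bromoprop-2-en-1-yl)phosphonate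
Conditions: neat, 125 °C, bromoethane distilled off
Reagents that add atoms: none
Why: Michaelis–Arbuzov reaction takes place only at the allylic bromide, the vinylic bromide being inert to SN2 attack, which leaves the handle for the cross-coupling.

Step 9
Reactants: 11 methyl (2Z,5R,6R)-5-ethynyl-8-iodo-5,6-dimethyloct-2-enoate; 14 diethyl (2-bromoprop-2-en-1-yl)phosphonate
Product: 16 methyl (2Z,5R,6R)-9-[(diethoxyphosphoryl)methyl]-5-ethynyl-5,6-dimethyldeca-2,9-dienoate, via alkylzinc iodide 15 (not isolated)
Conditions: Zn dust (activated with BrCH2CH2Br and Me3SiCl), LiCl, THF, 40 °C; then 14, Pd(OAc)2 (3 mol %), SPhos (6 mol %), THF, 25 → 45 °C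
Reagents that add atoms: none
Why: Negishi coupling: zinc insertion into the primary iodide tolerates the ester and the terminal alkyne, and palladium-catalysed sp3–sp2 coupling with the vinyl bromide forms C1–C2 while installing the C1 methylidene and C10 as an allylic phosphonate in one operation.

Step 10
Reactants: 16 methyl (2Z,5R,6R)-9-[(diethoxyphosphoryl)methyl]-5-ethynyl-5,6-dimethyldeca-2,9-dienoate
Product: 17 methyl (2Z,5S,6R)-9-[(diethoxyphosphoryl)methyl]-5,6-dimethyl-5-(2-oxoethyl)deca-2,9-dienoate
Conditions: [CpRu(NCMe)(6-tBu-2-Ph2P-C5H3N)2]PF6 (5 mol %), acetone/H2O 4:1, 70 °C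
Reagents that add atoms: water, O
Why: Anti-Markovnikov alkyne hydration through a ruthenium vinylidene, with water delivered to the terminal carbon by the pyridyl phosphine, should give the C12 aldehyde and leave the enoate and the 1,1-disubstituted alkene alone.

Step 11
Reactants: 17 methyl (2Z,5S,6R)-9-[(diethoxyphosphoryl)methyl]-5,6-dimethyl-5-(2-oxoethyl)deca-2,9-dienoate; 18 3-bromofuran
Product: 21 methyl (2Z,5S,6R)-9-[(diethoxyphosphoryl)methyl]-5-[(2R)-2-(furan-3-yl)-2-hydroxyethyl]-5,6-dimethyldeca-2,9-dienoate, via 3-furyllithium 19 (not isolated), via ethyl(3-furyl)zinc 20 (not isolated)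
Conditions: 18, n-BuLi, t-BuOMe, −78 °C; EtZnCl, −78 → 0 °C; N,N,N',N'-tetraethylethylenediamine; (−)-MIB (3-exo-morpholinoisoborneol, 10 mol %), 17, toluene, −10 °C; aq. NH4Cl
Reagents that add atoms: none
Why: Amino-alcohol-catalysed asymmetric aryl transfer from a mixed aryl(alkyl)zinc to an aldehyde: the ligand-bound zinc alkoxide directs the furyl group to one face of the C12 aldehyde (R), the remote C4/C5 centres having little influence, and the organozinc does not add to the ester or deprotonate the phosphonate.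

Step 12
Reactants: 21 methyl (2Z,5S,6R)-9-[(diethoxyphosphoryl)methyl]-5-[(2R)-2-(furan-3-yl)-2-hydroxyethyl]-5,6-dimethyldeca-2,9-dienoate
Product: 22 diethyl {(5R,6S,8Z)-6-[(2R)-2-(furan-3-yl)-2-hydroxyethyl]-10-hydroxy-5,6-dimethyl-2-methylidenedec-8-en-1-yl}phosphonate
Conditions: iBu2AlH (4 equiv), CH2Cl2, −78 °C; Rochelle salt work-up
Reagents that add atoms: none
Why: Hydride (DIBAL-H) reduction of the conjugated ester gives the Z allylic alcohol at C9 by 1,2-addition with the alkene geometry retained, while the phosphonate diester is not reduced at this temperature.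

Step 13
Reactants: 22 diethyl {(5R,6S,8Z)-6-[(2R)-2-(furan-3-yl)-2-hydroxyethyl]-10-hydroxy-5,6-dimethyl-2-methylidenedec-8-en-1-yl}phosphonate
Product: 23 diethyl {(5R,6S,8Z)-6-[(2R)-2-(furan-3-yl)-2-(triethylsilyloxy)ethyl]-5,6-dimethyl-2-methylidene-10-(triethylsilyloxy)dec-8-en-1-yl}phosphonate
Conditions: Et3SiCl, imidazole, DMAP (cat.), CH2Cl2, 0 → 25 °C
Reagents that add atoms: chlorotriethylsilane, CC[Si](Cl)(CC)CC
Why: Silyl ether formation masks both hydroxyl groups in one operation so that the strong base of the next step meets no acidic O–H.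

Step 14
Reactants: 23 diethyl {(5R,6S,8Z)-6-[(2R)-2-(furan-3-yl)-2-(triethylsilyloxy)ethyl]-5,6-dimethyl-2-methylidene-10-(triethylsilyloxy)dec-8-en-1-yl}phosphonate
Product: 24 methyl (6R,7S,9Z)-2-(diethoxyphosphoryl)-7-[(2R)-2-(furan-3-yl)-2-(triethylsilyloxy)ethyl]-6,7-dimethyl-3-methylidene-11-(triethylsilyloxy)undec-9-enoate (both C2 epimers)
Conditions: LiN(iPr)2 (2.2 equiv), THF, −78 °C; ClCO2Me (1.1 equiv); AcOH quench at −78 °C
Reagents that add atoms: methyl chloroformate, COC(=O)Cl
Why: C-acylation of the lithium-chelated α-carbanion of the allylic phosphonate with a chloroformate places the ester on C10; the second equivalent of base absorbs the more acidic product, and kinetic α-protonation on the cold quench should keep the C1 alkene exocyclic, the new C10 centre being lost later.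

Step 15
Reactants: 24 methyl (6R,7S,9Z)-2-(diethoxyphosphoryl)-7-[(2R)-2-(furan-3-yl)-2-(triethylsilyloxy)ethyl]-6,7-dimethyl-3-methylidene-11-(triethylsilyloxy)undec-9-enoate
Product: 25 methyl (6R,7S,9Z)-2-(diethoxyphosphoryl)-7-[(2R)-2-(furan-3-yl)-2-hydroxyethyl]-11-hydroxy-6,7-dimethyl-3-methylideneundec-9-enoate
Conditions: HF·pyridine, pyridine, THF, 0 °C
Reagents that add atoms: none
Why: Fluoride-mediated desilylation in a pyridine buffer removes both triethylsilyl groups without the acid that would ionise the furyl carbinol or the base that would move the C1 alkene into conjugation.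

Step 16
Reactants: 25 methyl (6R,7S,9Z)-2-(diethoxyphosphoryl)-7-[(2R)-2-(furan-3-yl)-2-hydroxyethyl]-11-hydroxy-6,7-dimethyl-3-methylideneundec-9-enoate
Product: 26 methyl (6R,7S,9Z)-2-(diethoxyphosphoryl)-7-[(2R)-2-(furan-3-yl)-2-hydroxyethyl]-6,7-dimethyl-3-methylidene-11-oxoundec-9-enoate
Conditions: TEMPO (10 mol %), PhI(OAc)2 (1.1 equiv), CH2Cl2, 25 °C
Reagents that add atoms: none
Why: Oxoammonium (TEMPO) oxidation is sterically selective for the primary allylic C9 alcohol over the secondary C12 carbinol and is mild enough to give the Z-enal without isomerisation.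

Step 17
Reactants: 26 methyl (6R,7S,9Z)-2-(diethoxyphosphoryl)-7-[(2R)-2-(furan-3-yl)-2-hydroxyethyl]-6,7-dimethyl-3-methylidene-11-oxoundec-9-enoate
Product: 27 methyl (1E,3Z,6S,7R)-6-[(2R)-2-(furan-3-yl)-2-hydroxyethyl]-6,7-dimethyl-10-methylidenecyclodeca-1,3-diene-1-carboxylate
Conditions: LiCl (10 equiv), DBU (3 equiv), MeCN, 25 °C, 26 added by syringe pump to a final concentration of 1 mM
Reagents that add atoms: none
Why: Intramolecular Horner–Wadsworth–Emmons olefination under LiCl/amine (Masamune–Roush) conditions at high dilution: only the adduct formed at C10 can lose phosphate, so the ambident anion is funnelled to the C9=C10 alkene with the C1 methylidene untouched, while the Z C7=C8 alkene and the quaternary C5 bend the chain towards the ten-membered ring, in which C8 and C1 can only be cis about C9=C10.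

Step 18
Reactants: 27 methyl (1E,3Z,6S,7R)-6-[(2R)-2-(furan-3-yl)-2-hydroxyethyl]-6,7-dimethyl-10-methylidenecyclodeca-1,3-diene-1-carboxylate; 28 (R)-2-methylbutanoic acid
Product: 29 methyl (1E,3Z,6S,7R)-6-[(2R)-2-(furan-3-yl)-2-{[(2R)-2-methylbutanoyl]oxy}ethyl]-6,7-dimethyl-10-methylidenecyclodeca-1,3-diene-1-carboxylate (the target)
Conditions: N,N'-diisopropylcarbodiimide, DMAP (cat.), CH2Cl2, 0 °C
Reagents that add atoms: none
Why: Steglich esterification acylates the C12 hydroxyl with retention at C12, and at 0 °C with catalytic DMAP the α-centre of the simple alkanoic acid should not epimerise.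

**Compound list**

1 | methyl vinyl ketone | CC(=O)C=C | starting material
2 | 2-(triisopropylsilyloxy)buta-1,3-diene | C=CC(=C)O[Si](C(C)C)(C(C)C)C(C)C | intermediate
3 | tiglic aldehyde, (E)-2-methylbut-2-enal | C/C=C(\C)C=O | starting material
4 | (1R,6R)-1,6-dimethyl-4-(triisopropylsilyloxy)cyclohex-3-ene-1-carbaldehyde, methyl groups cis | C1=C(O[Si](C(C)C)(C(C)C)C(C)C)C[C@@H](C)[C@](C)(C=O)C1 | intermediate
5 | (4R,5R)-4-ethynyl-4,5-dimethyl-1-(triisopropylsilyloxy)cyclohex-1-ene | C1=C(O[Si](C(C)C)(C(C)C)C(C)C)C[C@@H](C)[C@](C)(C#C)C1 | intermediate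
6 | triisopropylsilyl (3R,4R)-4-ethynyl-3,4-dimethyl-6-oxohexanoate (not isolated) | CC(C)[Si](OC(=O)C[C@@H](C)[C@](C)(C#C)CC=O)(C(C)C)C(C)C | intermediate
7 | (3R,4R)-4-ethynyl-3,4-dimethyl-6-oxohexanoic acid | OC(=O)C[C@@H](C)[C@](C)(C#C)CC=O | intermediate
8 | (3R,4R,6Z)-4-ethynyl-8-methoxy-3,4-dimethyl-8-oxooct-6-enoic acid | OC(=O)C[C@@H](C)[C@](C)(C#C)C/C=C\C(=O)OC | intermediate
9 | mixed anhydride of 8 with isobutyl carbonic acid (not isolated) | CC(C)COC(=O)OC(=O)C[C@@H](C)[C@](C)(C#C)C/C=C\C(=O)OC | intermediate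
10 | methyl (2Z,5R,6R)-5-ethynyl-8-hydroxy-5,6-dimethyloct-2-enoate | OCC[C@@H](C)[C@](C)(C#C)C/C=C\C(=O)OC | intermediate
11 | methyl (2Z,5R,6R)-5-ethynyl-8-iodo-5,6-dimethyloct-2-enoate | ICC[C@@H](C)[C@](C)(C#C)C/C=C\C(=O)OC | intermediate
12 | 2,3-dibromopropene | C=C(Br)CBr | starting material
13 | triethyl phosphite | CCOP(OCC)OCC | starting material
14 | diethyl (2-bromoprop-2-en-1-yl)phosphonate | C=C(Br)CP(=O)(OCC)OCC | intermediate
15 | [(3R,4R,6Z)-4-ethynyl-8-methoxy-3,4-dimethyl-8-oxooct-6-en-1-yl]zinc iodide (not isolated) | I[Zn]CC[C@@H](C)[C@](C)(C#C)C/C=C\C(=O)OC | intermediate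
16 | methyl (2Z,5R,6R)-9-[(diethoxyphosphoryl)methyl]-5-ethynyl-5,6-dimethyldeca-2,9-dienoate | CCOP(=O)(OCC)CC(=C)CC[C@@H](C)[C@](C)(C#C)C/C=C\C(=O)OC | intermediate
17 | methyl (2Z,5S,6R)-9-[(diethoxyphosphoryl)methyl]-5,6-dimethyl-5-(2-oxoethyl)deca-2,9-dienoate | CCOP(=O)(OCC)CC(=C)CC[C@@H](C)[C@](C)(CC=O)C/C=C\C(=O)OC | intermediate
18 | 3-bromofuran | Brc1ccoc1 | starting material
19 | 3-furyllithium (not isolated) | [Li]c1ccoc1 | intermediate
20 | ethyl(3-furyl)zinc (not isolated) | CC[Zn]c1ccoc1 | intermediate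
21 | methyl (2Z,5S,6R)-9-[(diethoxyphosphoryl)methyl]-5-[(2R)-2-(furan-3-yl)-2-hydroxyethyl]-5,6-dimethyldeca-2,9-dienoate | CCOP(=O)(OCC)CC(=C)CC[C@@H](C)[C@](C)(C[C@@H](O)c1ccoc1)C/C=C\C(=O)OC | intermediate
22 | diethyl {(5R,6S,8Z)-6-[(2R)-2-(furan-3-yl)-2-hydroxyethyl]-10-hydroxy-5,6-dimethyl-2-methylidenedec-8-en-1-yl}phosphonate | CCOP(=O)(OCC)CC(=C)CC[C@@H](C)[C@](C)(C[C@@H](O)c1ccoc1)C/C=C\CO | intermediate
23 | bis(triethylsilyl) ether of 22 | CCOP(=O)(OCC)CC(=C)CC[C@@H](C)[C@](C)(C[C@@H](O[Si](CC)(CC)CC)c1ccoc1)C/C=C\CO[Si](CC)(CC)CC | intermediate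
24 | methyl (6R,7S,9Z)-2-(diethoxyphosphoryl)-7-[(2R)-2-(furan-3-yl)-2-(triethylsilyloxy)ethyl]-6,7-dimethyl-3-methylidene-11-(triethylsilyloxy)undec-9-enoate, both C2 epimers | CCOP(=O)(OCC)C(C(=O)OC)C(=C)CC[C@@H](C)[C@](C)(C[C@@H](O[Si](CC)(CC)CC)c1ccoc1)C/C=C\CO[Si](CC)(CC)CC | intermediate
25 | methyl (6R,7S,9Z)-2-(diethoxyphosphoryl)-7-[(2R)-2-(furan-3-yl)-2-hydroxyethyl]-11-hydroxy-6,7-dimethyl-3-methylideneundec-9-enoate, both C2 epimers | CCOP(=O)(OCC)C(C(=O)OC)C(=C)CC[C@@H](C)[C@](C)(C[C@@H](O)c1ccoc1)C/C=C\CO | intermediate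
26 | methyl (6R,7S,9Z)-2-(diethoxyphosphoryl)-7-[(2R)-2-(furan-3-yl)-2-hydroxyethyl]-6,7-dimethyl-3-methylidene-11-oxoundec-9-enoate, both C2 epimers | CCOP(=O)(OCC)C(C(=O)OC)C(=C)CC[C@@H](C)[C@](C)(C[C@@H](O)c1ccoc1)C/C=C\C=O | intermediate
27 | methyl (1E,3Z,6S,7R)-6-[(2R)-2-(furan-3-yl)-2-hydroxyethyl]-6,7-dimethyl-10-methylidenecyclodeca-1,3-diene-1-carboxylate | C=C1CC[C@@H](C)[C@](C)(C[C@@H](O)c2ccoc2)C/C=C\C=C/1C(=O)OC | intermediate
28 | (R)-2-methylbutanoic acid | CC[C@@H](C)C(=O)O | starting material
29 | methyl (1E,3Z,6S,7R)-6-[(2R)-2-(furan-3-yl)-2-{[(2R)-2-methylbutanoyl]oxy}ethyl]-6,7-dimethyl-10-methylidenecyclodeca-1,3-diene-1-carboxylate | C=C1CC[C@@H](C)[C@](C)(C[C@@H](OC(=O)[C@H](C)CC)c2ccoc2)C/C=C\C=C/1C(=O)OC | target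

**Step count and risks**

Total step count: 18. Longest linear sequence: 17 steps (steps 1–7 and 9–18 from methyl vinyl ketone); step 8 is a one-step side branch.

Steps most likely to fail:

1. Step 17 (ring closure). Chain-to-chain olefination may outrun closure of the strained ten-membered ring. The amine base may also isomerise the Z-enal to the E-enal, which cannot reach C10, or shuttle a proton so that the C1 methylidene drifts into conjugation. The fallback closes the ring by metathesis at C7=C8 instead of olefination at C9=C10. It sets out from 24. Intermolecular Horner–Wadsworth–Emmons reaction with acrolein (LiCl, DBU, MeCN) should give the tetraene ester F1, in which the two acrolein carbons next to C10 take the places of C9 and C8. Ring-closing metathesis (second-generation Hoveyda–Grubbs catalyst, toluene, 80 °C, high dilution) between the new terminal vinyl group and the C7 end of the Z alkene, with loss of the old C8–C9 unit as a volatile allyl ether, should give the macrocyclic silyl ether F2. HF·pyridine then returns the route to 27, before step 18.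

2. Step 2 (cycloaddition). The hindered α,β-disubstituted enal may react slowly, so that the acid-labile diene is consumed by protodesilylation or a Mukaiyama-type addition, and facial discrimination may erode at the higher temperature then needed. The fallback replaces catalyst control by a racemic cycloaddition and a resolution. It sets out from 2 and 3. Me2AlCl (20 mol %, CH2Cl2, −78 °C) should give 4 together with its mirror image ent-4 F3. Condensation of the mixture with (1S,2S)-N,N'-dimethyl-1,2-diphenylethane-1,2-diamine (Et2O, molecular sieves) gives the diastereomeric aminal of 4 F4 and aminal of ent-4 F5, which are separated by chromatography or crystallisation. Brief hydrolysis of F4 (dilute aqueous AcOH, THF, 0 °C) returns 4, and the route continues at step 3.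

3. Step 10 (alkyne hydration). Vinylidene formation at an alkyne flanked by a quaternary carbon may stall, and the phosphonate may bind the catalyst, so the alkyne would be recovered or hydrated in the Markovnikov sense. The fallback attaches the furan to the alkyne first and introduces the oxygen afterwards. It sets out from 16. Sonogashira coupling with 18 (Pd(PPh3)2Cl2, CuI, iPr2NH, 50 °C) gives the furyl alkyne F6. Ph3PAuNTf2-catalysed hydration (wet 1,4-dioxane, 60 °C), with water adding at the furyl-bearing and less hindered carbon, gives the furyl ketone F7. Oxazaborolidine-catalysed reduction ((S)-2-methyl-CBS-oxazaborolidine, catecholborane, toluene, −78 °C) returns the route to 21, so that steps 10 and 11 are both replaced and the route continues at step 12.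

Further compounds
F1 | step 17 | methyl (2E,6R,7S,9Z)-7-[(2R)-2-(furan-3-yl)-2-(triethylsilyloxy)ethyl]-6,7-dimethyl-3-methylidene-2-[(E)-prop-2-en-1-ylidene]-11-(triethylsilyloxy)undec-9-enoate (acrolein-derived diene trans to the ester) | C=C/C=C(/C(=O)OC)C(=C)CC[C@@H](C)[C@](C)(C[C@@H](O[Si](CC)(CC)CC)c1ccoc1)C/C=C\CO[Si](CC)(CC)CC
F2 | step 17 | triethylsilyl ether of 27 at C12 | C=C1CC[C@@H](C)[C@](C)(C[C@@H](O[Si](CC)(CC)CC)c2ccoc2)C/C=C\C=C/1C(=O)OC
F3 | step 2 | ent-4, (1S,6S)-1,6-dimethyl-4-(triisopropylsilyloxy)cyclohex-3-ene-1-carbaldehyde | C1=C(O[Si](C(C)C)(C(C)C)C(C)C)C[C@H](C)[C@@](C)(C=O)C1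
F4 | step 2 | aminal of 4 with (1S,2S)-N,N'-dimethyl-1,2-diphenylethane-1,2-diamine (2-substituted 1,3-dimethyl-4,5-diphenylimidazolidine) | CN1[C@@H](c2ccccc2)[C@H](c3ccccc3)N(C)C1[C@]4(C)CC=C(O[Si](C(C)C)(C(C)C)C(C)C)C[C@H]4C
F5 | step 2 | aminal of ent-4 with the same diamine | CN1[C@@H](c2ccccc2)[C@H](c3ccccc3)N(C)C1[C@@]4(C)CC=C(O[Si](C(C)C)(C(C)C)C(C)C)C[C@@H]4C
F6 | step 10 | methyl (2Z,5R,6R)-9-[(diethoxyphosphoryl)methyl]-5-[(furan-3-yl)ethynyl]-5,6-dimethyldeca-2,9-dienoate | CCOP(=O)(OCC)CC(=C)CC[C@@H](C)[C@](C)(C#Cc1ccoc1)C/C=C\C(=O)OC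
F7 | step 10 | methyl (2Z,5S,6R)-9-[(diethoxyphosphoryl)methyl]-5-[2-(furan-3-yl)-2-oxoethyl]-5,6-dimethyldeca-2,9-dienoate | CCOP(=O)(OCC)CC(=C)CC[C@@H](C)[C@](C)(CC(=O)c1ccoc1)C/C=C\C(=O)OC
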